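The runs were generated by integration with made-up constants, and the scatter is random.

I start from the leftover, the part of the charged left-handed and right-handed substrate that stands in neither product. The single-handed free catalyst and the reagent turn the two substrates into products, and I want to know how the two new flasks compare.

| flask | left-handed substrate | right-handed substrate | reagent | free catalyst | impurity | remark | time |
|---|---|---|---|---|---|---|---|
| teal | 0.050 M | 0.050 M | 0.19 M | 0.16 mM | 24 µM | run made earlier |  |
| ochre | 0.050 M | 0.050 M | 0.41 M | 0.16 mM | 24 µM | run made earlier |  |
| grey | 0.050 M | 0.050 M | 0.58 M | 0.16 mM | 24 µM | run made earlier |  |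
| theta | 0.050 M | 0.050 M | 0.200 M | 0.16 mM | 24 µM |  | 2.5 h |
| beta | 0.050 M | 0.050 M | 0.800 M | 0.16 mM | 24 µM |  | 2.5 h |

- teal (time / min: left-handed product / %, right-handed product / %): 10.0: 36.3, 0.7; 25.0: 55.3, 1.9; 50.0: 72.5, 1.0; 80.0: 84.0, 2.6; 120: 91.8, 1.8
- ochre (time / min: left-handed product / %, right-handed product / %): 8.00: 47.6, 0.4; 15.0: 59.1, 2.1; 30.0: 72.4, 3.2; 60.0: 85.7, 3.2; 120: 94.4, 4.6
- grey (time / min: left-handed product / %, right-handed product / %): 20.0: 67.3, 2.6; 40.0: 80.8, 4.3; 60.0: 87.1, 5.3; 80.0: 92.0, 5.4; 120: 93.6, 5.5

(standard deviation of a reading: 0.5 percentage points)

- free catalyst is single-handed; left-handed substrate and right-handed substrate are mirror images of each other, charged as a racemate, each of them at the stated concentration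
- an excess is the difference of the two amounts in percent of their sum
- an excess is below zero if the other one leads

1. the winner by excess of left-handed product over right-handed product in the product; "neither" if no more than 2 percentage points parts them (theta / beta / neither)
2. excess of left-handed product over right-handed product in the product at the end, theta
3. excess of left-handed product over right-handed product in the product at the end, beta

Teal is the nearest run to theta, with 0.19 M of reagent against 0.200 M and an equal charge otherwise. Teal's leftover L reads 13.4% at 80.0 min and 6.40% at 120 min, which reads as a decay of 0.0185 /min. As an estimate, I carry that decay on to theta's end: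

L = 6.40% × exp(−0.0185 /min × 30.0 min) = 3.68%

That is far less than teal's 91.8% of left-handed product. So I reckon theta's excess from the ratio of its two products.

Let ρ be right-handed product over left-handed product. The excess is then

e = (1 − ρ)/(1 + ρ)

The last readings give ρ = 0.0196 in teal, 0.0487 in ochre and 0.0588 in grey. Teal's 1.8% carries a scatter of 0.5 percentage points, so I pool the three runs:

λ = sum of ρ / sum of reagent charged = 0.108 /M

I carry this leak coefficient, ρ per unit of reagent charged. Teal's own excess reads 96.2%. My reckoning for the two new flasks is:

theta: ρ = λ × 0.200 M = 0.0215, e = 95.8%

beta: ρ = λ × 0.800 M = 0.0862, e = 84.1%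

So I choose theta, by 12 points.

The forecast names theta, with 95.3% for theta and 85.8% for beta, 1.7 points above my beta, and says of the ratio: “It rises with reagent, flattening slightly”.

The flask gives theta, with 95.4% for theta and 85.9% for beta.

    2 free catalyst ⇌ resting dimer (K = 4100 /M, k = 1760 /M/min)
    left-handed substrate ⇌ right-handed substrate (k = 0.0345 /min)
    reagent + free catalyst + left-handed substrate → free catalyst + left-handed product (k = 8750 /M²/min)
    free catalyst + impurity → spent catalyst (k = 51500 /M/min)
    reagent ⇌ dormant form (K = 0.214, k = 0.0240 /min)
    reagent + free catalyst + right-handed substrate → free catalyst + right-handed product (k = 94.8 /M²/min)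

At 2.50 h, beta's reagent stands at 72.1% of its charge, beside 0.123 M of dormant form. Beta's products give λ = 0.0948 /M, lower than my pooled value. For the neighbour flask, beta with 0.48 M of reagent, the pooled λ gives ρ = 0.0517 and e = 90.2%. That neighbour flask ends at 90.8%.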